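Assumption: the target has no stereocentre or other stereogenic element, so it is one achiral compound and needs no enantiocontrol. The only stereocentre on the route (in 4) is formed racemic and is destroyed in step 2.

**Retrosynthetic overview**
1. Target 11 ⇒ C6–Br (bromination ortho to a free 5-OH) ⇒ 10 ⇒ O-demethylation ⇒ 8 ⇒ two ring brominations ⇒ vanillin 6.
2. Vanillin 6 ⇒ oxidative decarboxylation ⇒ mandelic acid 4 ⇒ key C–C disconnection (aryl C1 to side-chain carbon): aldol-type addition of guaiacolate 1, a vinylogous enolate, to the aldehyde of glyoxylic acid 2.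
3. Each bromine goes to the site activated by the oxygen that is free at that stage: C3 by the 4-OH, C2 by the para 5-OMe, C6 by the liberated 5-OH.
4. The benzene ring is the only ring and is bought intact in guaiacol, so no ring is formed.

**Route**

Step 1
Reactants: 1 guaiacol (2-methoxyphenol); 2 glyoxylic acid (50 wt % aqueous solution)
Product: 4 (±)-4-hydroxy-3-methoxymandelic acid, via para-dienone aldol adduct 3 (not isolated)
Conditions: 1 (1.5 equiv), 2 (1.0 equiv, added slowly), NaOH (2.6 equiv), H2O, 0 °C → 20 °C, 24 h; aq HCl to pH 6, toluene wash (recovers 1); aq HCl to pH 1.5, EtOAc extraction, crystallisation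
Reagents that add atoms: none
Why: In this aldol-type addition (phenolate hydroxyalkylation), sodium guaiacolate acts as a vinylogous enolate whose unhindered para carbon attacks the very electrophilic aldehyde of glyoxylate, the dienone adduct 3 tautomerises irreversibly to the phenol, cold dilute alkali and excess 1 hold back ortho attack, double addition and Cannizzaro loss of 2, and the new carbinol centre is racemic and is erased in step 2.

Step 2
Reactants: 4 (±)-4-hydroxy-3-methoxymandelic acid
Product: 6 vanillin (4-hydroxy-3-methoxybenzaldehyde), via aryl glyoxylic acid 5 (not isolated)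
Conditions: Cu(OH)2 (2.3 equiv), NaOH (3 equiv), H2O, 95 °C, 3 h; filter; aq HCl to pH 2, 50 °C; toluene extraction
Reagents that add atoms: none
Why: In this oxidative decarboxylation of an α-hydroxy acid, divalent copper in hot alkali dehydrogenates the electron-rich benzylic carbinol to the α-keto acid 5 (being reduced to Cu2O), 5 loses CO2 on acidification to give the aldehyde, and the aldehyde resists further oxidation because it sits in the alkaline medium as its stabilised phenoxide.

Step 3
Reactants: 6 vanillin
Product: 7 5-bromovanillin (3-bromo-4-hydroxy-5-methoxybenzaldehyde)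
Conditions: Br2 (1.05 equiv), glacial AcOH, 20 °C, 2 h; ice-water, filter
Reagents that add atoms: bromine, BrBr
Why: In this electrophilic aromatic bromination the free 4-OH is the strongest director, its para position is blocked by the formyl group and one ortho position by OMe, so one equivalent of Br2 enters cleanly at the remaining ortho carbon.

Step 4
Reactants: 7 5-bromovanillin
Product: 8 2,3-dibromo-4-hydroxy-5-methoxybenzaldehyde
Conditions: Br2 (1.3 equiv), Fe powder (5 mol %), glacial AcOH, 20 → 70 °C, 5 h; aq NaHSO3, ice-water, filter
Reagents that add atoms: bromine, BrBr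
Why: In this electrophilic aromatic bromination catalysed by FeBr3 formed in situ, the sites next to the phenol are filled, so the methoxy group directs bromine to its para carbon C2, and the regiochemistry cannot harm the target because the last open position is brominated later anyway.

Step 5
Reactants: 8 2,3-dibromo-4-hydroxy-5-methoxybenzaldehyde
Product: 10 2,3-dibromo-4,5-dihydroxybenzaldehyde, via cyclic bromoborate 9 (not isolated)
Conditions: BBr3 (2.5 equiv, 1 M in CH2Cl2), CH2Cl2, −78 °C → 20 °C, 12 h; ice-water, EtOAc extraction
Reagents that add atoms: none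
Why: In this Lewis-acid aryl methyl ether cleavage, BBr3 binds the adjacent hydroxy and methoxy oxygens, bromide removes the methyl group by SN2 to give the chelated borate 9, and water hydrolyses the B–O bonds while the aryl bromides and the aldehyde come through unchanged.

Step 6
Reactants: 10 2,3-dibromo-4,5-dihydroxybenzaldehyde
Product: 11 2,3,6-tribromo-4,5-dihydroxybenzaldehyde (target)
Conditions: Br2 (1.3 equiv), glacial AcOH, dark, 20 → 50 °C, 6 h (HPLC control); aq NaHSO3, ice-water, filter, recrystallise from aq AcOH
Reagents that add atoms: bromine, BrBr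
Why: In this electrophilic aromatic bromination the newly freed 5-OH strongly activates its only open ortho carbon C6 (as in the easy ortho-bromination of 3-hydroxybenzaldehydes), and the anhydrous acidic medium keeps the phenols un-ionised, which suppresses ipso bromodeformylation and oxidation to the o-quinone.

**Compound list**
1 | guaiacol (2-methoxyphenol) | COc1ccccc1O | starting material
2 | glyoxylic acid | O=CC(=O)O | starting material
3 | 2-hydroxy-2-(3-methoxy-4-oxocyclohexa-2,5-dien-1-yl)acetic acid (racemic diastereomer mixture, not isolated) | COC1=CC(C(O)C(=O)O)C=CC1=O | intermediate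
4 | (±)-4-hydroxy-3-methoxymandelic acid (racemic) | COc1cc(C(O)C(=O)O)ccc1O | intermediate
5 | (4-hydroxy-3-methoxyphenyl)glyoxylic acid (not isolated) | COc1cc(C(=O)C(=O)O)ccc1O | intermediate
6 | vanillin (4-hydroxy-3-methoxybenzaldehyde) | COc1cc(C=O)ccc1O | intermediate
7 | 5-bromovanillin (3-bromo-4-hydroxy-5-methoxybenzaldehyde) | COc1cc(C=O)cc(Br)c1O | intermediate
8 | 2,3-dibromo-4-hydroxy-5-methoxybenzaldehyde | COc1cc(C=O)c(Br)c(Br)c1O | intermediate
9 | 2,6,7-tribromo-1,3,2-benzodioxaborole-5-carbaldehyde (not isolated) | O=Cc1cc2OB(Br)Oc2c(Br)c1Br | intermediate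
10 | 2,3-dibromo-4,5-dihydroxybenzaldehyde | O=Cc1cc(O)c(O)c(Br)c1Br | intermediate
11 | 2,3,6-tribromo-4,5-dihydroxybenzaldehyde (achiral) | O=Cc1c(Br)c(O)c(O)c(Br)c1Br | target

**Total step count:** 6. **Longest linear sequence:** 6 steps (1 → 4 → 6 → 7 → 8 → 10 → 11).

**Three steps most likely to fail (most risky first)**

Step 6. The risks are attack of bromine at C1 (para to the 4-OH) with loss of the formyl group, oxidation of the catechol, or a stalled reaction.
- The fallback sets out from 10 and comes back to the route at 11.
- The more acidic 4-OH of 10 (para to CHO, ortho to Br) is methylated selectively with MeI (1.05 equiv) and Li2CO3 in DMF at 40 °C. This gives 2,3-dibromo-5-hydroxy-4-methoxybenzaldehyde F1.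
- That compound has no free catechol and no para-hydroxyl push on C1, but it keeps the 5-OH that activates C6.
- Br2 and NaOAc in AcOH at 20 °C then give 2,3,6-tribromo-5-hydroxy-4-methoxybenzaldehyde F2.
- BBr3 in CH2Cl2 (−78 → 20 °C) converts this into 2,4,6,7-tetrabromo-1,3,2-benzodioxaborole-5-carbaldehyde F3, which ice-water hydrolyses to 11.

Step 1. The risks are ortho and double addition, Cannizzaro loss of glyoxylate in alkali, and a poor recovery of the very water-soluble acid.
- The fallback sets out from 1 and comes back to the route at 4.
- Guaiacol is hydroxyalkylated under acid instead of base with commercial diethyl oxomalonate (CCOC(=O)C(=O)C(=O)OCC) and ZnCl2 in AcOH at 40 °C. This electrophile cannot undergo a Cannizzaro reaction and is too bulky for ortho or double attack.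
- The product is the extractable, crystalline diethyl 2-hydroxy-2-(4-hydroxy-3-methoxyphenyl)propanedioate F4.
- Aqueous NaOH followed by HCl gives 2-hydroxy-2-(4-hydroxy-3-methoxyphenyl)propanedioic acid F5.
- On warming in dilute aqueous acid this loses one CO2 (malonic-acid decarboxylation) and gives 4.

Step 2. The risks are over-oxidation to vanillic acid, oxidative phenol coupling in hot alkali, or incomplete decarboxylation.
- The fallback sets out from 4 and comes back to the route at 6.
- The carboxyl group is reduced with BH3·THF (4 equiv, THF, 0 → 20 °C, aqueous work-up) to racemic 1-(4-hydroxy-3-methoxyphenyl)ethane-1,2-diol F6.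
- The glycol is cleaved with NaIO4 (1.0 equiv, THF/H2O, 0 °C, 20 min) to 6.
- This Malaprade cleavage runs in a cold neutral medium, so it can neither carry the aldehyde on to the acid nor couple the phenol.

**Further compounds**
F1 | step 6 | 2,3-dibromo-5-hydroxy-4-methoxybenzaldehyde | COc1c(O)cc(C=O)c(Br)c1Br
F2 | step 6 | 2,3,6-tribromo-5-hydroxy-4-methoxybenzaldehyde | COc1c(O)c(Br)c(C=O)c(Br)c1Br
F3 | step 6 | 2,4,6,7-tetrabromo-1,3,2-benzodioxaborole-5-carbaldehyde | O=Cc1c(Br)c2OB(Br)Oc2c(Br)c1Br
F4 | step 1 | diethyl 2-hydroxy-2-(4-hydroxy-3-methoxyphenyl)propanedioate | CCOC(=O)C(O)(C(=O)OCC)c1ccc(O)c(OC)c1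
F5 | step 1 | 2-hydroxy-2-(4-hydroxy-3-methoxyphenyl)propanedioic acid | COc1cc(ccc1O)C(O)(C(=O)O)C(=O)O
F6 | step 2 | 1-(4-hydroxy-3-methoxyphenyl)ethane-1,2-diol (racemic) | COc1cc(C(O)CO)ccc1O
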